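**Plan**
- Retrosynthesis: the enoate is cut at C13–C16 and C14–C15 (back to a terminal alkyne) and at C9–C11 (back to a C9 ketone and a butynyl Grignard reagent); the 6-OH is taken back to a plain enone; ring A is taken back to a seven-membered ring in which C18 sits between C3 and C4; that ring is cut at C4=C18 (metathesis) and C10–C1 (enolate alkylation), which leads to (S)-carvone.
- Forward: the carvone ring becomes ring B; two enolate alkylations make C10 quaternary; ring-closing metathesis onto the isopropenyl group closes a cycloheptene; epoxidation and a Lewis-acid 1,2-shift contract it to ring A and push C18 out as CHO on the new quaternary C4; ring B is then oxidised at C6, the C9 carbonyl is replaced by H and the side chain, and the enoate is completed.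
- Enabling feature: the trisubstituted oxirane C4(CH3)–C18(H) inside the seven-membered ring (C10, C1, C2, C3, C18, C4, C5). C4 is tertiary and ionises; C18 carries the oxygen (becomes C=O) and the ring CH2 C3 that migrates.
- Stereochemistry: C5 from (S)-carvone; C10 by alkylation anti to isopropenyl; C4 by epoxidation anti to the angular methyl followed by a shift with inversion; C6 by epoxidation anti to the two axial methyls; C9 by palladium hydride delivery anti to a tertiary carbonate; E-alkene by syn carboalumination.

Key step: step 5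

Assumption: intermediates are described with the labdane numbering of the target (C1–C10 decalin, C11–C16 side chain, C17/C19/C20 = methyls on C8/C4/C10, C18 = oxygenated carbon on C4); "H5 face" is the face of the bicycle that carries H5 (in the target also H9, 6-OH and C18) and "methyl face" the face of C20; 3 is used as its epimer mixture because step 2 makes that centre trigonal again.

Step 1
Reactants: 1 (S)-(+)-carvone
Product: 3 6-methylcarvone (epimer mixture at the new centre; trans epimer major), via lithium enolate 2 (not isolated)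
Conditions: LDA, THF, −78 °C; MeI, −78 → 0 °C
Reagents that add atoms: iodomethane, CI
Why: Kinetic deprotonation at the only enolisable alpha' carbon (future C10) and SN2 methylation (enolate alkylation) should give the methyl ketone as an epimer mixture, which is harmless because the centre is re-enolised in step 2.

Step 2
Reactants: 3 (6-methylcarvone); 4 (5-iodopent-1-ene)
Product: 6 (5R,6R)-2,6-dimethyl-6-(pent-4-en-1-yl)-5-(prop-1-en-2-yl)cyclohex-2-en-1-one, via lithium enolate 5 (not isolated)
Conditions: LDA, THF, −78 → 0 °C; DMPU, 4, −78 °C → rt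
Reagents that add atoms: none
Why: Enolate alkylation of the tetrasubstituted lithium enolate should occur on the face opposite the neighbouring isopropenyl group, so the pentenyl chain (C1–C3 plus future C18) ends up trans to isopropenyl and the C20 methyl cis, which is the C5/C10 relationship of the trans-decalin.

Step 3
Reactants: 6 (dialkylated carvone)
Product: 7 (1R,7R)-2,7,9-trimethylbicyclo[5.4.0]undeca-2,9-dien-8-one (trans-fused)
Conditions: second-generation Grubbs catalyst [RuCl2(=CHPh)(PCy3)(H2IMes)] (5 mol %), CH2Cl2, 40 °C
Reagents that add atoms: none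
Why: Ring-closing metathesis between the isopropenyl alkene and the terminal alkene should close the trans-fused cycloheptene (C4=C18 trisubstituted) with loss of ethene, the electron-poor enone alkene not taking part.

Step 4
Reactants: 7 (bicyclic dienone)
Product: 8 C4,C18-epoxide of 7 (oxirane oxygen on the H5 face)
Conditions: mCPBA, CH2Cl2, 0 °C
Reagents that add atoms: mCPBA, O=C(OO)c1cccc(Cl)c1
Why: Prilezhaev epoxidation should pick the electron-rich trisubstituted C4=C18 alkene over the enone and approach from the face opposite the axial angular methyl C20 (as with steroid ring-A alkenes), so the oxygen lies on the H5 face.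

Step 5
Reactants: 8 (epoxide)
Product: 9 (1S,4aR,8aR)-1,4a,6-trimethyl-5-oxo-1,2,3,4,4a,5,8,8a-octahydronaphthalene-1-carbaldehyde
Conditions: MABR [methylaluminium bis(4-bromo-2,6-di-tert-butylphenoxide), MeAl(OC6H2Br-tBu2)2] (2.5 equiv), CH2Cl2, −78 → −20 °C
Reagents that add atoms: none
Why: The bulky oxophilic aluminium Lewis acid binds the oxirane oxygen and the C4–O bond ionises because C4 is tertiary; as it lengthens, the ring methylene C3 on the other oxirane carbon shifts to the rear of C4 while the C18–O bond becomes the aldehyde carbonyl (Meinwald rearrangement in its alkyl-shift, semipinacol mode). The closest known reaction is the MABR-promoted conversion of 1-methylcycloalkene oxides into 1-methylcycloalkanecarbaldehydes with loss of one ring carbon. Ring A is therefore closed not by cyclisation but by a suprafacial 1,2-shift through a three-centre bridged transition state, which turns the seven-membered ring (C10, C1, C2, C3, C18, C4, C5) into the six-membered ring and leaves C18 outside it as CHO. The new quaternary centre C4 is controlled by the oxirane configuration: C3 enters anti to the departing oxygen (inversion at C4), so the oxirane on the H5 face should give CHO equatorial on the H5 face and the C19 methyl axial, cis to C20. The step needs cleavage at C4 and not at C18 (secured by tertiary versus secondary carbon) and migration of C3 in preference to the hydride on C18 (secured by the bulky aluminium reagent at low temperature, which is known to favour alkyl shift); the enone only ties up Lewis acid and is otherwise inert.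

Step 6
Reactants: 9 (keto aldehyde)
Product: 10 (4aR,5S,8aR)-5-(hydroxymethyl)-2,5,8a-trimethyl-4a,5,6,7,8,8a-hexahydronaphthalen-1(4H)-one
Conditions: NaBH4, MeOH/CH2Cl2, −78 → −40 °C
Reagents that add atoms: none
Why: Chemoselective borohydride reduction should take the aldehyde much faster than the conjugated ketone flanked by the quaternary C10, and no stereocentre is formed.

Step 7
Reactants: 10 (hydroxymethyl enone)
Product: 12 deconjugated ketone (C9 ketone; C6=C7 alkene; H8 on the H5 face), via dipotassium dienolate 11 (not isolated)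
Conditions: KOtBu (3 equiv), tBuOH, THF, 0 °C → rt; inverse quench into cold aq. AcOH
Reagents that add atoms: none
Why: Deconjugation by kinetic alpha-protonation of the extended dienolate (only the gamma hydrogens at C6 are acidic because C10 is quaternary) should move the alkene to C6=C7, protonation at C8 coming from the face opposite C20; the C8 centre is transient.

Step 8
Reactants: 12 (deconjugated ketone)
Product: 14 6,18-dihydroxy enone (C9 ketone; C7=C8; 6-OH on the H5 face), via epoxy ketone 13 (not isolated)
Conditions: mCPBA, CH2Cl2, 0 °C; then Et3N, rt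
Reagents that add atoms: mCPBA, O=C(OO)c1cccc(Cl)c1
Why: Epoxidation of the isolated C6=C7 alkene should occur anti to the axial methyls C19 and C20 and be guided by the C18 hydroxyl on the same face (Henbest effect), and E1cB opening of the beta,gamma-epoxy ketone then restores the enone without touching the C6–O bond, so the 6-OH is equatorial on the H5 face.

Step 9
Reactants: 14 (dihydroxy enone)
Product: 15 6,18-bis(tert-butyldimethylsilyl) ether of 14
Conditions: TBSOTf (2.5 equiv), 2,6-lutidine, CH2Cl2, −78 → 0 °C
Reagents that add atoms: tert-butyldimethylsilyl triflate, CC(C)(C)[Si](C)(C)OS(=O)(=O)C(F)(F)F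
Why: Standard silylation of the primary and the secondary allylic hydroxyl gives ethers that should survive the organometallic, palladium and aluminium steps that follow.

Step 10
Reactants: 15 (bis-silyl ether enone); 16 ((4-bromobut-1-yn-1-yl)trimethylsilane)
Product: 19 C9 tertiary allylic methyl carbonate (OCO2CH3 on the methyl face; silylbutynyl chain on the H5 face), via Grignard reagent 17 (not isolated), via bromomagnesium alkoxide 18 (not isolated)
Conditions: 16, Mg, THF; then 15, LaCl3·2LiCl (30 mol %), THF, 0 °C; then ClCO2Me, 0 °C → rt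
Reagents that add atoms: methyl chloroformate, COC(=O)Cl
Why: Lanthanide-assisted Grignard 1,2-addition to the hindered enone carbonyl (no alpha hydrogens) should come from the face opposite the axial C20 methyl, which places the new oxygen on the methyl face, and the alkoxide is acylated in the same flask to the tertiary allylic carbonate.

Step 11
Reactants: 19 (tertiary allylic carbonate)
Product: 20 bis-silyl ether with H9 on the H5 face (C7=C8 alkene; silylbutynyl chain equatorial on C9)
Conditions: Pd(OAc)2 (5 mol %), PBu3 (20 mol %), HCO2H, Et3N, THF, 40 °C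
Reagents that add atoms: none
Why: In this Tsuji formate hydrogenolysis zerovalent palladium should ionise the carbonate with inversion to a pi-allyl complex on the H5 face and deliver hydride from the metal to the more substituted terminus C9 on that face, which sets H9 (side chain cis to C20) and keeps the C7=C8 alkene, as in the known generation of ring-fusion hydrogens from allylic formates.

Step 12
Reactants: 20 (silylalkyne)
Product: 21 terminal alkyne (C13≡C14–H)
Conditions: K2CO3 (cat.), MeOH, rt
Reagents that add atoms: none
Why: Base-catalysed methanolysis should cleave only the alkynyl C–Si bond, the silyl ethers being stable under these conditions.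

Step 13
Reactants: 21 (terminal alkyne)
Product: 23 6,18-bis(tert-butyldimethylsilyl) ether of the target, via alkenylalane 22 (not isolated)
Conditions: Me3Al (3 equiv), Cp2ZrCl2 (0.3 equiv), CH2Cl2, 0 °C → rt; then ClCO2Me, 0 °C → rt
Reagents that add atoms: trimethylaluminium, C[Al](C)C; methyl chloroformate, COC(=O)Cl
Why: Negishi zirconium-catalysed carboalumination adds methyl (to C13) and aluminium (to C14) syn across the alkyne, and acylation of the alkenylalane with retention should fix the E geometry of the 3-methyl-2-enoate.

Step 14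
Reactants: 23 (bis-silyl ether)
Product: 24 methyl (2E)-5-[(1R,4R,4aS,5S,8aS)-4-hydroxy-5-(hydroxymethyl)-2,5,8a-trimethyl-1,4,4a,5,6,7,8,8a-octahydronaphthalen-1-yl]-3-methylpent-2-enoate (target)
Conditions: HF·pyridine, pyridine, THF, 0 °C → rt
Reagents that add atoms: none
Why: Buffered fluoride desilylation should free both hydroxyls without touching the enoate or ionising the allylic alcohol.

**Compound list**
1 | (S)-(+)-carvone, (5S)-2-methyl-5-(prop-1-en-2-yl)cyclohex-2-en-1-one | O=C1C(C)=CC[C@H](C(C)=C)C1 | starting material
2 | kinetic lithium enolate of 1 (deprotonated at the CH2 next to C=O) | [Li]OC1=C[C@@H](C(C)=C)CC=C1C | intermediate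
3 | (5S,6R)-2,6-dimethyl-5-(prop-1-en-2-yl)cyclohex-2-en-1-one (6-methylcarvone; major trans epimer shown) | O=C1C(C)=CC[C@H](C(C)=C)[C@H]1C | intermediate
4 | 5-iodopent-1-ene | C=CCCCI | starting material
5 | lithium enolate of 3 | [Li]OC1=C(C)[C@@H](C(C)=C)CC=C1C | intermediate
6 | (5R,6R)-2,6-dimethyl-6-(pent-4-en-1-yl)-5-(prop-1-en-2-yl)cyclohex-2-en-1-one (pentenyl trans to isopropenyl) | O=C1C(C)=CC[C@H](C(C)=C)[C@@]1(C)CCCC=C | intermediate
7 | (1R,7R)-2,7,9-trimethylbicyclo[5.4.0]undeca-2,9-dien-8-one (trans-fused; H5 anti to C20) | O=C1C(C)=CC[C@@H]2C(C)=CCCC[C@@]12C | intermediate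
8 | C4,C18-epoxide of 7, oxygen on the H5 face | O=C1C(C)=CC[C@@H]2[C@@]3(C)O[C@H]3CCC[C@@]12C | intermediate
9 | (1S,4aR,8aR)-1,4a,6-trimethyl-5-oxo-1,2,3,4,4a,5,8,8a-octahydronaphthalene-1-carbaldehyde (trans-decalin; CHO equatorial on the H5 face) | O=C1C(C)=CC[C@@H]2[C@@](C)(C=O)CCC[C@@]12C | intermediate
10 | (4aR,5S,8aR)-5-(hydroxymethyl)-2,5,8a-trimethyl-4a,5,6,7,8,8a-hexahydronaphthalen-1(4H)-one | O=C1C(C)=CC[C@@H]2[C@@](C)(CO)CCC[C@@]12C | intermediate
11 | dipotassium dienolate alkoxide of 10 | [K]OC1=C(C)C=C[C@@H]2[C@@](C)(CO[K])CCC[C@@]12C | intermediate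
12 | deconjugated ketone: C9 ketone, C6=C7, H8 on the H5 face, C18 alcohol | O=C1[C@H](C)C=C[C@@H]2[C@@](C)(CO)CCC[C@@]12C | intermediate
13 | C6,C7-epoxide of 12, oxygen on the H5 face | O=C1[C@H](C)[C@H]3O[C@H]3[C@@H]2[C@@](C)(CO)CCC[C@@]12C | intermediate
14 | 6,18-dihydroxy enone: C9 ketone, C7=C8, 6-OH on the H5 face | O=C1C(C)=C[C@@H](O)[C@@H]2[C@@](C)(CO)CCC[C@@]12C | intermediate
15 | 6,18-bis(tert-butyldimethylsilyl) ether of 14 | O=C1C(C)=C[C@@H](O[Si](C)(C)C(C)(C)C)[C@@H]2[C@@](C)(CO[Si](C)(C)C(C)(C)C)CCC[C@@]12C | intermediate
16 | (4-bromobut-1-yn-1-yl)trimethylsilane | C[Si](C)(C)C#CCCBr | starting material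
17 | [4-(trimethylsilyl)but-3-yn-1-yl]magnesium bromide | C[Si](C)(C)C#CCC[Mg]Br | intermediate
18 | bromomagnesium C9 alkoxide (oxygen on the methyl face, chain on the H5 face) | C[Si](C)(C)C#CCC[C@@]1(O[Mg]Br)C(C)=C[C@@H](O[Si](C)(C)C(C)(C)C)[C@@H]2[C@@](C)(CO[Si](C)(C)C(C)(C)C)CCC[C@@]12C | intermediate
19 | C9 tertiary allylic methyl carbonate | C[Si](C)(C)C#CCC[C@@]1(OC(=O)OC)C(C)=C[C@@H](O[Si](C)(C)C(C)(C)C)[C@@H]2[C@@](C)(CO[Si](C)(C)C(C)(C)C)CCC[C@@]12C | intermediate
20 | bis-silyl ether with H9 on the H5 face, C7=C8, 4-(trimethylsilyl)but-3-ynyl chain on C9 | C[Si](C)(C)C#CCC[C@@H]1C(C)=C[C@@H](O[Si](C)(C)C(C)(C)C)[C@@H]2[C@@](C)(CO[Si](C)(C)C(C)(C)C)CCC[C@@]12C | intermediate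
21 | terminal alkyne (20 without the alkynyl silyl group) | C#CCC[C@@H]1C(C)=C[C@@H](O[Si](C)(C)C(C)(C)C)[C@@H]2[C@@](C)(CO[Si](C)(C)C(C)(C)C)CCC[C@@]12C | intermediate
22 | (E)-alkenyl(dimethyl)alane (Al on C14, new methyl on C13) | C[Al](C)/C=C(\C)CC[C@@H]1C(C)=C[C@@H](O[Si](C)(C)C(C)(C)C)[C@@H]2[C@@](C)(CO[Si](C)(C)C(C)(C)C)CCC[C@@]12C | intermediate
23 | 6,18-bis(tert-butyldimethylsilyl) ether of the target | COC(=O)/C=C(\C)CC[C@@H]1C(C)=C[C@@H](O[Si](C)(C)C(C)(C)C)[C@@H]2[C@@](C)(CO[Si](C)(C)C(C)(C)C)CCC[C@@]12C | intermediate
24 | methyl (2E)-5-[(1R,4R,4aS,5S,8aS)-4-hydroxy-5-(hydroxymethyl)-2,5,8a-trimethyl-1,4,4a,5,6,7,8,8a-octahydronaphthalen-1-yl]-3-methylpent-2-enoate (CNP0149445.1) | COC(=O)/C=C(\C)CC[C@@H]1C(C)=C[C@@H](O)[C@@H]2[C@@](C)(CO)CCC[C@@]12C | target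

**Count and risks**
Total step count: 14. Longest linear sequence: 14 steps, from (S)-carvone (1).

Steps most likely to fail:

1. Step 5. Hydride migration from C18 may outrun migration of C3 and leave the seven-membered ring intact, or a long-lived C4 cation may lose the stereochemical memory of the oxirane. The fallback sets out from 8 and returns at 10. Isomerisation of 8 with LiClO4 in hot benzene (hydride-shift conditions) would give the seven-membered-ring ketone F1. Chlorination with SO2Cl2 at the more substituted alpha carbon C4, from the H5 face, would give the tertiary alpha-chloro ketone F2. Favorskii rearrangement with NaOMe in DME (the C3 enolate closes the cyclopropanone with inversion at C4, and methoxide opens it toward the less substituted carbanion C3) would give the ring-contracted methyl ester F3 with the C4 configuration of 9. LiAlH4 would reduce ester and ketone to the diol F4 (either C9 epimer serves), and MnO2 would re-oxidise only the allylic alcohol to give 10.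

2. Step 11. Ionisation of the very hindered tertiary carbonate may be slow (or the carbonate may not form cleanly in step 10), hydride may be delivered to C7 instead of C9, or facial control may leak. The fallback sets out from 15 with Grignard reagent 17 and returns at 20. Aqueous work-up of the addition would give the tertiary allylic alcohol F5. Oxidative transposition with pyridinium chlorochromate (C5H5NH[CrO3Cl]) would give the transposed enone F6 (C7 ketone, C8=C9). Luche reduction (NaBH4, CeCl3·7H2O, MeOH) from the H5 face would give the allylic alcohol F7 with the 7-OH on the methyl face. Myers reductive transposition (2-nitrobenzenesulfonylhydrazide, PPh3, DEAD, THF, −30 °C → rt) would pass through the inverted sulfonylhydrazine F8 and the allylic diazene F9, whose retro-ene loss of N2 places hydrogen on C9 on the H5 face and the alkene at C7=C8, giving 20.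

3. Step 2. C-alkylation of the hindered tetrasubstituted enolate by an unactivated primary iodide may be slow, so that proton transfer, O-alkylation or elimination of HI from 4 takes over. The fallback sets out from 3 and returns at 6. Alkylation of enolate 5 with allyl bromide (activated electrophile, same anti-to-isopropenyl approach) would give 6-allyl-6-methylcarvone F10. Hydroboration of its monosubstituted alkene with 9-BBN would give the B-alkyl borane F11, and B-alkyl Suzuki coupling with vinyl bromide (Pd(dppf)Cl2, K3PO4, THF/H2O) would give 6.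

**Further compounds**
F1 | step 5 | seven-membered-ring ketone (C18 ketone, C4 as CH(CH3); hydride-shift isomer of 8) | O=C1C(C)=CC[C@@H]2[C@@H](C)C(=O)CCC[C@@]12C
F2 | step 5 | alpha-chloro ketone (Cl on C4, H5 face) | O=C1C(C)=CC[C@@H]2[C@@](C)(Cl)C(=O)CCC[C@@]12C
F3 | step 5 | methyl ester analogue of 9 (C18 as CO2CH3) | O=C1C(C)=CC[C@@H]2[C@@](C)(C(=O)OC)CCC[C@@]12C
F4 | step 5 | diol (C9 allylic alcohol and C18 alcohol) | O[C@@H]1C(C)=CC[C@@H]2[C@@](C)(CO)CCC[C@@]12C
F5 | step 11 | C9 tertiary allylic alcohol (protonated 18) | C[Si](C)(C)C#CCC[C@@]1(O)C(C)=C[C@@H](O[Si](C)(C)C(C)(C)C)[C@@H]2[C@@](C)(CO[Si](C)(C)C(C)(C)C)CCC[C@@]12C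
F6 | step 11 | transposed enone (C7 ketone, C8=C9) | C[Si](C)(C)C#CCCC1=C(C)C(=O)[C@@H](O[Si](C)(C)C(C)(C)C)[C@@H]2[C@@](C)(CO[Si](C)(C)C(C)(C)C)CCC[C@@]12C
F7 | step 11 | allylic alcohol (7-OH on the methyl face, C8=C9) | C[Si](C)(C)C#CCCC1=C(C)[C@H](O)[C@@H](O[Si](C)(C)C(C)(C)C)[C@@H]2[C@@](C)(CO[Si](C)(C)C(C)(C)C)CCC[C@@]12C
F8 | step 11 | N-allyl-N-(2-nitrobenzenesulfonyl)hydrazine (N on C7, H5 face) | C[Si](C)(C)C#CCCC1=C(C)[C@@H](N(N)S(=O)(=O)c3ccccc3[N+](=O)[O-])[C@@H](O[Si](C)(C)C(C)(C)C)[C@@H]2[C@@](C)(CO[Si](C)(C)C(C)(C)C)CCC[C@@]12C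
F9 | step 11 | allylic diazene (N=NH on C7, H5 face) | C[Si](C)(C)C#CCCC1=C(C)[C@@H](N=N)[C@@H](O[Si](C)(C)C(C)(C)C)[C@@H]2[C@@](C)(CO[Si](C)(C)C(C)(C)C)CCC[C@@]12C
F10 | step 2 | 6-allyl-6-methylcarvone (allyl trans to isopropenyl) | O=C1C(C)=CC[C@H](C(C)=C)[C@@]1(C)CC=C
F11 | step 2 | B-alkyl-9-BBN adduct of F10 | O=C1C(C)=CC[C@H](C(C)=C)[C@@]1(C)CCCB1C2CCCC1CCC2
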